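## Retrosynthetic overview

1. Guangsangon N ⇐ global MOM removal ⇐ intermolecular Diels–Alder of the (2S)-flavanone diene **14** with the 2′-hydroxychalcone **19**. The cyclohexene is the last ring formed, and its three stereocentres are created in this step.
2. Diene **14** ⇐ Suzuki coupling (dienyl-Bpin **12**) and C4 oxidation of bromoflavan-4-ol **10**. The pyran ring of **10** is closed by intramolecular SNAr (aryl–O bond), so the benzylic C–O bond is never broken.
3. Flavanone C2 ⇐ 1,3-anti hydroxyl-directed reduction of aryl ketone **4**, made from an aryllithium and (S)-3-hydroxy-γ-butyrolactone **3**. The lactone carbinol carbon later becomes the C4 carbonyl (periodate cleavage, aryl-Grignard addition, oxidation).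
4. Chalcone **19** ⇐ Claisen–Schmidt condensation. Ring order: chroman C-ring, then cyclohexene.
5. Stereochemistry: all absolute configuration comes from lactone **3**. C2 is too remote to bias the diene faces, so the two exo adducts form as diastereomers and the correct one is separated.

Assumption: cyclohexene descriptors (3R,4R,5S) use C1 = C–CH3 and C3 = the carbon bearing the flavanone aryl; the target is the all-trans (exo-type) adduct with a (2S)-flavanone.

## Route

**Step 1**
Reactants: **1**, 4,6-dibromobenzene-1,3-diol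
Product: **2**, 1,5-dibromo-2,4-bis(methoxymethoxy)benzene
Conditions: MOMCl (2.5 equiv), i-Pr2NEt, CH2Cl2, 0 °C → rt
Reagents that add atoms: chloromethyl methyl ether (MOMCl), COCCl
Why: Williamson-type O-alkylation of both phenols; the MOM ethers stabilise the later ortho-aryllithium and tolerate every basic step.

**Step 2**
Reactants: **2**, 1,5-dibromo-2,4-bis(methoxymethoxy)benzene; **3**, (S)-3-hydroxy-γ-butyrolactone [(4S)-4-hydroxyoxolan-2-one]
Product: **4**, (3S)-1-[5-bromo-2,4-bis(methoxymethoxy)phenyl]-3,4-dihydroxybutan-1-one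
Conditions: **2** (2.3 equiv), n-BuLi (2.2 equiv), THF, −78 °C; then **3** (1.0 equiv), −78 → −40 °C; aq. NH4Cl
Reagents that add atoms: none
Why: Mono Br/Li exchange then acyl substitution on the lactone (one ArLi equivalent deprotonates the OH, the second adds and the tetrahedral alkoxide stops at the ketone); the lactone stereocentre is carried unchanged as C3.

**Step 3**
Reactants: **4**
Product: **5**, (1S,3S)-1-[5-bromo-2,4-bis(methoxymethoxy)phenyl]butane-1,3,4-triol
Conditions: Me4NBH(OAc)3 (5 equiv), MeCN/AcOH (1:1), −30 → 0 °C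
Reagents that add atoms: none
Why: Evans–Saksena hydroxyl-directed reduction; intramolecular hydride delivery from the C3-O-bound borohydride through a chair six-membered transition state gives the 1,3-anti diol, setting the benzylic carbinol (future C2) as S.

**Step 4**
Reactants: **5**
Product: **6**, (3S)-3-[5-bromo-2,4-bis(methoxymethoxy)phenyl]-3-hydroxypropanal
Conditions: NaIO4 (1.3 equiv), THF/pH 7 buffer, 0 °C, 30 min; used crude
Reagents that add atoms: none
Why: Malaprade glycol cleavage touches only the vicinal 3,4-diol and excises CH2OH as formaldehyde, turning the lactone-derived carbinol into the future C4 aldehyde while the benzylic centre is untouched.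

**Step 5**
Reactants: **7**, 4-bromo-3-fluorophenol
Product: **8**, 1-bromo-2-fluoro-4-(methoxymethoxy)benzene
Conditions: MOMCl, i-Pr2NEt, CH2Cl2, 0 °C → rt
Reagents that add atoms: chloromethyl methyl ether (MOMCl), COCCl
Why: Simple phenol O-alkylation giving the A-ring precursor with F placed to become the C8a–O1 site.

**Step 6**
Reactants: **6**; **8**
Product: **9**, (1S,3RS)-1-[5-bromo-2,4-bis(methoxymethoxy)phenyl]-3-[2-fluoro-4-(methoxymethoxy)phenyl]propane-1,3-diol
Conditions: **8** (3.2 equiv), i-PrMgCl·LiCl (3.0 equiv), THF, 0 °C → rt; then crude **6** added slowly at −40 → 0 °C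
Reagents that add atoms: none
Why: Br/Mg exchange and Grignard 1,2-addition (inverse addition into excess reagent outruns retro-aldol or dehydration of the β-hydroxy aldehyde); the new carbinol is an irrelevant epimer mixture that is oxidised to C=O in step 10.

**Step 7**
Reactants: **9**
Product: **10**, (2S,4RS)-2-[5-bromo-2,4-bis(methoxymethoxy)phenyl]-7-(methoxymethoxy)-3,4-dihydro-2H-chromen-4-ol
Conditions: KOtBu (2.5 equiv), DMF, 70 °C
Reagents that add atoms: none
Why: Intramolecular SNAr (6-membered closure) of the benzylic alkoxide on the aryl fluoride; only the aryl–O bond is made, so C2 keeps its S configuration, and the other alkoxide cannot cyclise (4-membered ring).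

**Step 8**
Reactants: **11**, 2-methylbut-1-en-3-yne
Product: **12**, 4,4,5,5-tetramethyl-2-[(1E)-3-methylbuta-1,3-dien-1-yl]-1,3,2-dioxaborolane
Conditions: HBpin (1.1 equiv), Cp2Zr(H)Cl (5 mol %), Et3N (10 mol %), neat, 60 °C
Reagents that add atoms: pinacolborane, CC1(C)OBOC1(C)C
Why: Zr-catalysed syn, anti-Markovnikov hydroboration of the terminal alkyne gives the (E)-dienylboronate.

**Step 9**
Reactants: **10**; **12**
Product: **13**, (2S,4RS)-2-{2,4-bis(methoxymethoxy)-5-[(1E)-3-methylbuta-1,3-dien-1-yl]phenyl}-7-(methoxymethoxy)-3,4-dihydro-2H-chromen-4-ol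
Conditions: **12** (1.5 equiv), Pd(dppf)Cl2 (5 mol %), K2CO3, 1,4-dioxane/H2O (5:1), 80 °C
Reagents that add atoms: none
Why: Suzuki–Miyaura coupling with retention of E geometry; it is run at the carbinol stage so that no base-sensitive flavanone is exposed to aqueous carbonate.

**Step 10**
Reactants: **13**
Product: **14**, (2S)-2-{2,4-bis(methoxymethoxy)-5-[(1E)-3-methylbuta-1,3-dien-1-yl]phenyl}-7-(methoxymethoxy)-2,3-dihydro-4H-chromen-4-one
Conditions: Dess–Martin periodinane, NaHCO3, CH2Cl2, 0 °C → rt
Reagents that add atoms: none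
Why: Buffered Dess–Martin oxidation of the benzylic alcohol removes the C4 epimer mixture and tolerates the diene; the neutral conditions avoid retro-oxa-Michael opening, so C2 stays S.

**Step 11**
Reactants: **15**, 1-(2,4-dihydroxyphenyl)ethanone
Product: **16**, 1-[2-hydroxy-4-(methoxymethoxy)phenyl]ethanone
Conditions: MOMCl (1.1 equiv), K2CO3, acetone, rt
Reagents that add atoms: chloromethyl methyl ether (MOMCl), COCCl
Why: Selective O-alkylation of the 4-OH; the 2-OH is hydrogen-bonded to the carbonyl and stays free, as the cycloaddition requires.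

**Step 12**
Reactants: **17**, 2,4-dihydroxybenzaldehyde
Product: **18**, 2,4-bis(methoxymethoxy)benzaldehyde
Conditions: MOMCl (2.6 equiv), NaH, DMF, 0 °C → rt
Reagents that add atoms: chloromethyl methyl ether (MOMCl), COCCl
Why: Exhaustive O-alkylation (NaH is needed for the chelated 2-OH).

**Step 13**
Reactants: **16**; **18**
Product: **19**, (2E)-3-[2,4-bis(methoxymethoxy)phenyl]-1-[2-hydroxy-4-(methoxymethoxy)phenyl]prop-2-en-1-one
Conditions: KOH (50% aq.), EtOH, rt, 36 h; then AcOH to pH 6
Reagents that add atoms: none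
Why: Claisen–Schmidt aldol condensation gives the thermodynamic E-enone.

**Step 14**
Reactants: **14**; **19**
Product: **20**, (2S)-2-{5-[(1R,5S,6R)-5-[2,4-bis(methoxymethoxy)phenyl]-6-[2-hydroxy-4-(methoxymethoxy)benzoyl]-3-methylcyclohex-2-en-1-yl]-2,4-bis(methoxymethoxy)phenyl}-7-(methoxymethoxy)-2,3-dihydro-4H-chromen-4-one (all-trans cyclohexene)
Conditions: **19** (2 equiv), BHT (cat.), PhMe, 160 °C, sealed tube, 36 h; SiO2 then preparative HPLC
Reagents that add atoms: none
Why: Thermal intermolecular Diels–Alder with the H-bond-activated 2′-hydroxy enone: ortho/para regiochemistry, the E-enone fixes 4,5-trans and the aroyl-exo transition state gives 3,4-trans; C2 gives no useful facial bias, so two exo and two endo adducts form in roughly equal amounts as diastereomers and the (3R,4R,5S) isomer **20** is isolated chromatographically.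

**Step 15**
Reactants: **20**
Product: **21**, guangsangon N, (2S)-2-{5-[(1R,5S,6R)-6-(2,4-dihydroxybenzoyl)-5-(2,4-dihydroxyphenyl)-3-methylcyclohex-2-en-1-yl]-2,4-dihydroxyphenyl}-7-hydroxy-2,3-dihydro-4H-chromen-4-one
Conditions: TMSOTf, 2,2′-bipyridyl, CH2Cl2, 0 °C → rt; then H2O/THF, rt
Reagents that add atoms: none
Why: Non-protic cleavage of all six aryl MOM ethers via aryl silyl ethers that hydrolyse on work-up; this avoids the hot protic acid or base that would open the flavanone at C2 or cyclise phenols onto the cyclohexene, and no stereocentre is touched.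

## Compound list

1 | 4,6-dibromobenzene-1,3-diol | Oc1cc(O)c(Br)cc1Br | starting material
2 | 1,5-dibromo-2,4-bis(methoxymethoxy)benzene | COCOc1cc(OCOC)c(Br)cc1Br | intermediate
3 | (S)-3-hydroxy-γ-butyrolactone | O=C1C[C@H](O)CO1 | starting material (chiral)
4 | (3S)-1-[5-bromo-2,4-bis(methoxymethoxy)phenyl]-3,4-dihydroxybutan-1-one | COCOc1cc(OCOC)c(Br)cc1C(=O)C[C@H](O)CO | intermediate
5 | (1S,3S)-1-[5-bromo-2,4-bis(methoxymethoxy)phenyl]butane-1,3,4-triol | COCOc1cc(OCOC)c(Br)cc1[C@@H](O)C[C@H](O)CO | intermediate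
6 | (3S)-3-[5-bromo-2,4-bis(methoxymethoxy)phenyl]-3-hydroxypropanal | COCOc1cc(OCOC)c(Br)cc1[C@@H](O)CC=O | intermediate
7 | 4-bromo-3-fluorophenol | Oc1ccc(Br)c(F)c1 | starting material
8 | 1-bromo-2-fluoro-4-(methoxymethoxy)benzene | COCOc1ccc(Br)c(F)c1 | intermediate
9 | (1S,3RS)-1-[5-bromo-2,4-bis(methoxymethoxy)phenyl]-3-[2-fluoro-4-(methoxymethoxy)phenyl]propane-1,3-diol | COCOc1cc(OCOC)c(Br)cc1[C@@H](O)CC(O)c1ccc(OCOC)cc1F | intermediate
10 | (2S,4RS)-2-[5-bromo-2,4-bis(methoxymethoxy)phenyl]-7-(methoxymethoxy)chroman-4-ol | COCOc1cc(OCOC)c(Br)cc1[C@@H]1CC(O)c2ccc(OCOC)cc2O1 | intermediate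
11 | 2-methylbut-1-en-3-yne | C=C(C)C#C | starting material
12 | 4,4,5,5-tetramethyl-2-[(1E)-3-methylbuta-1,3-dien-1-yl]-1,3,2-dioxaborolane | CC(=C)/C=C/B1OC(C)(C)C(C)(C)O1 | intermediate
13 | (2S,4RS)-2-{2,4-bis(methoxymethoxy)-5-[(1E)-3-methylbuta-1,3-dien-1-yl]phenyl}-7-(methoxymethoxy)chroman-4-ol | COCOc1cc(OCOC)c(/C=C/C(C)=C)cc1[C@@H]1CC(O)c2ccc(OCOC)cc2O1 | intermediate
14 | (2S)-2-{2,4-bis(methoxymethoxy)-5-[(1E)-3-methylbuta-1,3-dien-1-yl]phenyl}-7-(methoxymethoxy)chroman-4-one | COCOc1cc(OCOC)c(/C=C/C(C)=C)cc1[C@@H]1CC(=O)c2ccc(OCOC)cc2O1 | intermediate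
15 | 1-(2,4-dihydroxyphenyl)ethanone | CC(=O)c1ccc(O)cc1O | starting material
16 | 1-[2-hydroxy-4-(methoxymethoxy)phenyl]ethanone | CC(=O)c1ccc(OCOC)cc1O | intermediate
17 | 2,4-dihydroxybenzaldehyde | O=Cc1ccc(O)cc1O | starting material
18 | 2,4-bis(methoxymethoxy)benzaldehyde | COCOc1ccc(C=O)c(OCOC)c1 | intermediate
19 | (2E)-3-[2,4-bis(methoxymethoxy)phenyl]-1-[2-hydroxy-4-(methoxymethoxy)phenyl]prop-2-en-1-one | COCOc1ccc(C(=O)/C=C/c2ccc(OCOC)cc2OCOC)c(O)c1 | intermediate
20 | hexa-MOM all-trans adduct, (2S; 3R,4R,5S-cyclohexene) | CC1=C[C@@H](c2cc([C@@H]3CC(=O)c4ccc(OCOC)cc4O3)c(OCOC)cc2OCOC)[C@H](C(=O)c2ccc(OCOC)cc2O)[C@@H](c2ccc(OCOC)cc2OCOC)C1 | intermediate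
21 | guangsangon N | CC1=C[C@@H](c2cc([C@@H]3CC(=O)c4ccc(O)cc4O3)c(O)cc2O)[C@H](C(=O)c2ccc(O)cc2O)[C@@H](c2ccc(O)cc2O)C1 | target

## Summary

Total steps: 15.
Longest linear sequence: 10 steps (1 → 2 → 4 → 5 → 6 → 9 → 10 → 13 → 14 → 20 → 21; steps 1–4, 6, 7, 9, 10, 14, 15).

Three steps most likely to fail:

1. **Step 14 (Diels–Alder).** Exo/endo is roughly 1:1 and C2 gives no facial bias, so at best about a quarter of the adduct mixture is **20**, and the two exo diastereomers differ only at a remote centre and may be hard to separate. Fallback: make the cycloaddition intramolecular.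
   - Esterify the C4-OH of one C4 epimer of **13** with (E)-3-[2,4-bis(methoxymethoxy)phenyl]acrylic acid.
   - Run the tethered macrolactone Diels–Alder, where C2/C4 sit on the tether and can select the diene face and exo/endo mode.
   - Open the lactone with 2,4-bis(methoxymethoxy)phenyllithium to the aryl ketone, then oxidise the freed C4-OH.

2. **Step 7 (SNAr on a non-activated fluoroarene).** It may be slow, or the aryl bromide may suffer under hot alkoxide. Fallback: switch to metal-catalysed C–O coupling.
   - Build the B ring from 4-bromoresorcinol so there is no second bromide.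
   - Use 2-bromo-1-iodo-4-(methoxymethoxy)benzene (I/Mg exchange) in step 6.
   - Close the ring with CuI/Me4phen/Cs2CO3 (retention at C2).
   - Install the 5′-bromide afterwards with NBS (para to the 2′-OMOM).

3. **Step 15 (sixfold MOM removal).** The product's C2–O1 bond is benzylic to a 2,4-dihydroxyaryl ring (risk of ring opening and C2 epimerisation), and neighbouring phenols can add to the cyclohexene. Fallback: change the protecting-group plan to benzyl ethers throughout (compatible with steps 1–14) and finish with BCl3/pentamethylbenzene at −78 °C or brief Pd/C hydrogenolysis.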